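**Plan**

1. Enabling feature: in ring A (C1'–C6') the gem-dimethyl carbon C1' is bonded to C6' next to a C4'=C5' alkene. This is the pattern left when the C5'=C6' alkene of an open-chain dienone attacks a C1' tertiary cation and H4' is lost. Ring B (C1–C6) contains the same C1–C6 bond.
2. Cuts: C11=C12 and C11'=C12' (Wittig) give a C10 dialdehyde and two C15 phosphonium salts. C9=C10 and C9'=C10' (Horner–Wadsworth–Emmons) lead back to two 3-oxygenated α-ionones of opposite handedness. In each ionone the ring bond C1–C6 is cut, then C7–C8 (Heck), the C5–methyl bond (carboalumination) and the two C–C bonds flanking the carbinol unit (epichlorohydrin).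
3. Forward, rings: (R)-epichlorohydrin gives the acyclic acetoxy dienone, and ring A is closed in step 6. (S)-Epichlorohydrin gives the mirror-image ring in step 17. That ring becomes ring B by hydroxyl-directed epoxidation of C4=C5 and base-induced epoxide opening, which moves the alkene to C5=C6 and leaves the 3,4-cis-diol.
4. Forward, chain: ring B C15 salt plus C10 dialdehyde gives the C25 apo-aldehyde; the ring A C15 salt then gives the C40 chain; desilylation comes last.
5. Stereochemistry: C3' comes from (R)- and C3 from (S)-epichlorohydrin. C6' comes from the chair-like ring closure (chain trans to C3'–O). C4 comes from the hydroxyl-directed epoxidation, whose C4–O bond is kept.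

Key step: step 6

Remark: ring positions carry carotenoid numbers (C1 gem-dimethyl carbon, C5 methyl-bearing carbon, C6 chain-bearing carbon; primed for ring A), and acyclic precursors are numbered as the ring they become. IUPAC locants of the ring B cyclohexenyl group run the other way, so carotenoid (3S,4R) reads (4S,3R) there. The C10 dialdehyde 36 and lithium acetylide–ethylenediamine 5 are assumed to be catalogue chemicals.

**Ring A series**

Step 1
Reactants: 1 (R)-epichlorohydrin; 2 isopropenylmagnesium bromide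
Product: 4 (R)-2-(2-methylprop-2-en-1-yl)oxirane, via chlorohydrin 3 (not isolated)
Conditions: CuI (10 mol %), THF, −40 → 0 °C; then 50% aq. NaOH, rt; distilled
Reagents that add atoms: none
Why: Copper-catalysed Grignard opening of the epoxide at its CH2 terminus, then Williamson ring closure onto the CH2Cl carbon; no bond at the stereocentre is touched, so the configuration of 1 passes into 4.

Step 2
Reactants: 4 (R)-2-(2-methylprop-2-en-1-yl)oxirane; 5 lithium acetylide–ethylenediamine complex
Product: 6 (R)-2-methylhept-1-en-6-yn-4-ol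
Conditions: DMSO, 0 °C → rt; H2O
Reagents that add atoms: none
Why: SN2 opening of the terminal epoxide by acetylide at the unsubstituted carbon, a standard route to homopropargylic alcohols; the stereocentre is a spectator.

Step 3
Reactants: 6 (R)-2-methylhept-1-en-6-yn-4-ol
Product: 8 (1E,4R)-1-iodo-2,6-dimethylhepta-1,6-dien-4-ol, via alkenylalane 7 (not isolated)
Conditions: AlMe3 (3 equiv), Cp2ZrCl2 (25 mol %), CH2Cl2, 0 °C → rt; then I2, THF, −30 °C; aq. K2CO3
Reagents that add atoms: trimethylaluminium C[Al](C)C; iodine II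
Why: Negishi zirconium-catalysed carboalumination adds Me–Al syn across the terminal alkyne with aluminium on the terminal carbon, and iodinolysis with retention gives the (E)-iodide; the hydroxyl is masked in the flask as its aluminium alkoxide and the 1,1-disubstituted alkene is not carbometalated.

Step 4
Reactants: 8 (1E,4R)-1-iodo-2,6-dimethylhepta-1,6-dien-4-ol; 9 methyl vinyl ketone
Product: 10 (3E,5E,8R)-8-hydroxy-6,10-dimethylundeca-3,5,10-trien-2-one
Conditions: 9 (3 equiv), Pd(OAc)2 (5 mol %), Bu4NCl, NaHCO3, DMF, 40 °C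
Reagents that add atoms: none
Why: Heck reaction under ligand-free phase-transfer conditions: oxidative addition of the alkenyl iodide to zerovalent palladium with retention, insertion of the enone and syn β-hydride elimination give the (3E,5E)-dienone; the E geometry of 8 keeps palladium away from the isopropenyl group, so no ring can form.

Step 5
Reactants: 10 (3E,5E,8R)-8-hydroxy-6,10-dimethylundeca-3,5,10-trien-2-one
Product: 11 (3E,5E,8R)-6,10-dimethyl-2-oxoundeca-3,5,10-trien-8-yl acetate
Conditions: Ac2O, pyridine, DMAP (cat.), CH2Cl2, 0 °C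
Reagents that add atoms: acetic anhydride CC(=O)OC(C)=O
Why: DMAP-catalysed acylation of the secondary alcohol; it is placed after the Heck step so that the acetate, which sits β to the vinylogously acidic C4' methylene of the dienone, never meets warm carbonate base.

Step 6
Reactants: 11 (3E,5E,8R)-6,10-dimethyl-2-oxoundeca-3,5,10-trien-8-yl acetate
Product: 12 (3R,6R)-3-acetoxy-α-ionone
Conditions: 85% H3PO4, toluene, 15–25 °C, vigorous stirring; poured onto ice/NaHCO3
Reagents that add atoms: none
Why: H3PO4 protonates the isolated 1,1-disubstituted alkene at its CH2 terminus to give the tertiary C1' cation, C6' of the (E)-C5'=C6' alkene attacks it to form the C1'–C6' bond, and the tertiary C5' cation so formed loses a proton from C4'. The closest known reaction is the phosphoric acid cyclisation of pseudoionone to α-ionone; 11 differs only in the isopropenyl initiator (same cation) and the acetoxy group on the tether. Ring A closes in the 6-endo-trig mode (both alkene carbons end up in the ring) through a chair-like transition state. The new stereocentre C6' is set by C3': the acetate lies equatorial to avoid the forming axial C1' methyl, and the E alkene puts C7' equatorial, so C3'–O and C6'–C7' become 1,4-trans, i.e. (3R,6R). The step needs protonation of the terminal alkene, ε (C4'=C5') rather than β or γ regiochemistry, and survival of the ester: the O-protonated dienone has no productive pathway of its own, proton loss at C4' is the kinetic course in H3PO4 at or below room temperature, and the electron-poor acetate oxygen should make the allylic C3'–O bond of 12 much harder to ionise than that of a free alcohol.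

Step 7
Reactants: 12 (3R,6R)-3-acetoxy-α-ionone
Product: 13 (3R,6R)-3-hydroxy-α-ionone
Conditions: K2CO3 (0.2 equiv), MeOH, 0 °C
Reagents that add atoms: none
Why: Base-catalysed transesterification of the acetate with methanol; with catalytic carbonate at 0 °C ester exchange should outpace γ-deprotonation at C6', so neither loss of acetate nor epimerisation is expected.

Step 8
Reactants: 13 (3R,6R)-3-hydroxy-α-ionone
Product: 14 (3R,6R)-3-(tert-butyldimethylsilyloxy)-α-ionone
Conditions: TBSCl, imidazole, DMF, rt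
Reagents that add atoms: tert-butyldimethylsilyl chloride CC(C)(C)[Si](C)(C)Cl
Why: Imidazole-promoted silyl ether formation; the silyl ether is a poor leaving group and withstands the base and hydride steps that follow.

Step 9
Reactants: 14 (3R,6R)-3-(tert-butyldimethylsilyloxy)-α-ionone
Product: 15 ethyl (2E,4E)-5-[(1R,4R)-4-(tert-butyldimethylsilyloxy)-2,6,6-trimethylcyclohex-2-en-1-yl]-3-methylpenta-2,4-dienoate
Conditions: (EtO)2P(O)CH2CO2Et, NaH, THF, 0 → 40 °C; 9'Z isomer removed on silica
Reagents that add atoms: triethyl phosphonoacetate CCOC(=O)CP(=O)(OCC)OCC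
Why: Horner–Wadsworth–Emmons olefination of the methyl ketone with the preformed sodium phosphonate (no excess hydride, so C6' is not deprotonated); the 9'E ester should predominate.

Step 10
Reactants: 15 ring A C15 ester
Product: 16 (2E,4E)-5-[(1R,4R)-4-(tert-butyldimethylsilyloxy)-2,6,6-trimethylcyclohex-2-en-1-yl]-3-methylpenta-2,4-dien-1-ol
Conditions: i-Bu2AlH (2.5 equiv), CH2Cl2, −78 °C; aq. potassium sodium tartrate
Reagents that add atoms: none
Why: 1,2-Reduction of the conjugated ester to the allylic alcohol by the aluminium hydride; alkenes and silyl ether are inert.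

Step 11
Reactants: 16 ring A C15 alcohol
Product: 18 [(2E,4E)-5-[(1R,4R)-4-(tert-butyldimethylsilyloxy)-2,6,6-trimethylcyclohex-2-en-1-yl]-3-methylpenta-2,4-dien-1-yl]triphenylphosphonium bromide, via allylic bromide 17 (not isolated)
Conditions: CBr4 (1.2 equiv), PPh3 (1.25 equiv), CH2Cl2, −20 °C; then PPh3 (1.5 equiv), −20 °C → rt
Reagents that add atoms: carbon tetrabromide BrC(Br)(Br)Br; triphenylphosphine c1ccc(cc1)P(c1ccccc1)c1ccccc1
Why: Appel bromination under neutral conditions, then SN2 quaternisation of PPh3 by the allylic bromide in the same flask; no acid is present that could ionise the C3' allylic ether or move the ring alkene.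

**Ring B series**

Step 12
Reactants: 19 (S)-epichlorohydrin; 2 isopropenylmagnesium bromide
Product: 21 (S)-2-(2-methylprop-2-en-1-yl)oxirane, via chlorohydrin 20 (not isolated)
Conditions: CuI (10 mol %), THF, −40 → 0 °C; then 50% aq. NaOH, rt; distilled
Reagents that add atoms: none
Why: Same copper-catalysed epoxide opening and Williamson closure as step 1, on the enantiomer; the configuration of 19 is retained.

Step 13
Reactants: 21 (S)-2-(2-methylprop-2-en-1-yl)oxirane; 5 lithium acetylide–ethylenediamine complex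
Product: 22 (S)-2-methylhept-1-en-6-yn-4-ol
Conditions: DMSO, 0 °C → rt; H2O
Reagents that add atoms: none
Why: SN2 epoxide opening by acetylide at the CH2 terminus, as in step 2.

Step 14
Reactants: 22 (S)-2-methylhept-1-en-6-yn-4-ol
Product: 24 (1E,4S)-1-iodo-2,6-dimethylhepta-1,6-dien-4-ol, via alkenylalane 23 (not isolated)
Conditions: AlMe3 (3 equiv), Cp2ZrCl2 (25 mol %), CH2Cl2, 0 °C → rt; then I2, THF, −30 °C; aq. K2CO3
Reagents that add atoms: trimethylaluminium C[Al](C)C; iodine II
Why: Negishi carboalumination (syn Me–Al addition) and iodinolysis with retention, as in step 3, give the (E)-iodide.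

Step 15
Reactants: 24 (1E,4S)-1-iodo-2,6-dimethylhepta-1,6-dien-4-ol; 9 methyl vinyl ketone
Product: 25 (3E,5E,8S)-8-hydroxy-6,10-dimethylundeca-3,5,10-trien-2-one
Conditions: 9 (3 equiv), Pd(OAc)2 (5 mol %), Bu4NCl, NaHCO3, DMF, 40 °C
Reagents that add atoms: none
Why: Heck reaction as in step 4, with retention of the iodide geometry and an E enone from syn β-hydride elimination.

Step 16
Reactants: 25 (3E,5E,8S)-8-hydroxy-6,10-dimethylundeca-3,5,10-trien-2-one
Product: 26 (3E,5E,8S)-6,10-dimethyl-2-oxoundeca-3,5,10-trien-8-yl acetate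
Conditions: Ac2O, pyridine, DMAP (cat.), CH2Cl2, 0 °C
Reagents that add atoms: acetic anhydride CC(=O)OC(C)=O
Why: DMAP-catalysed acylation, as in step 5.

Step 17
Reactants: 26 (3E,5E,8S)-6,10-dimethyl-2-oxoundeca-3,5,10-trien-8-yl acetate
Product: 27 (3S,6S)-3-acetoxy-α-ionone
Conditions: 85% H3PO4, toluene, 15–25 °C, vigorous stirring; poured onto ice/NaHCO3
Reagents that add atoms: none
Why: The cation–olefin cyclisation of step 6 on the enantiomer (6-endo closure of C1–C6 through the chair with equatorial acetate, loss of H4); the C6 centre it sets is erased in step 20, so here only the C4=C5 regiochemistry and an intact C3–O bond matter.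

Step 18
Reactants: 27 (3S,6S)-3-acetoxy-α-ionone
Product: 28 (3S,6S)-3-hydroxy-α-ionone
Conditions: K2CO3 (0.2 equiv), MeOH, 0 °C
Reagents that add atoms: none
Why: Carbonate-catalysed transesterification, as in step 7.

Step 19
Reactants: 28 (3S,6S)-3-hydroxy-α-ionone
Product: 29 (3S,4S,5R,6S)-4,5-epoxy-3-hydroxy-4,5-dihydro-α-ionone (oxirane oxygen cis to the C3 hydroxyl)
Conditions: mCPBA (1.1 equiv), NaHCO3, CH2Cl2, 0 °C
Reagents that add atoms: 3-chloroperoxybenzoic acid O=C(OO)c1cccc(Cl)c1
Why: Henbest (hydroxyl-directed Prilezhaev) epoxidation: hydrogen bonding to the C3 hydroxyl delivers the peracid to the syn face, which in the 3,6-trans compound is also the face away from the C6 side chain, and this sets C4; the electron-poor enone alkene does not react.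

Step 20
Reactants: 29 (3S,4S,5R,6S)-4,5-epoxy-3-hydroxy-4,5-dihydro-α-ionone
Product: 30 (3S,4R)-3,4-dihydroxy-β-ionone
Conditions: NaOMe (0.3 equiv), MeOH, 0 °C → rt
Reagents that add atoms: none
Why: Base-induced epoxide-to-allylic-alcohol isomerisation (vinylogous E1cB), known for α-ionone epoxide to 4-hydroxy-β-ionone: methoxide removes the γ-proton at C6 and the dienolate expels the C5–O bond; the C4–O bond is untouched, so the new hydroxyl stays cis to the C3 hydroxyl.

Step 21
Reactants: 30 (3S,4R)-3,4-dihydroxy-β-ionone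
Product: 31 (3S,4R)-3,4-bis(tert-butyldimethylsilyloxy)-β-ionone
Conditions: TBSOTf (2.4 equiv), 2,6-lutidine, CH2Cl2, −40 → 0 °C
Reagents that add atoms: tert-butyldimethylsilyl triflate CC(C)(C)[Si](C)(C)OS(=O)(=O)C(F)(F)F
Why: Silyl ether formation with the silyl triflate, needed for the hindered C4 hydroxyl; at this stage C4–O is allylic only to an electron-poor dienone and should not ionise.

Step 22
Reactants: 31 (3S,4R)-3,4-bis(tert-butyldimethylsilyloxy)-β-ionone
Product: 32 ethyl (2E,4E)-5-[(3R,4S)-3,4-bis(tert-butyldimethylsilyloxy)-2,6,6-trimethylcyclohex-1-en-1-yl]-3-methylpenta-2,4-dienoate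
Conditions: (EtO)2P(O)CH2CO2Et, NaH, THF, 0 → 45 °C; 9Z isomer removed on silica
Reagents that add atoms: triethyl phosphonoacetate CCOC(=O)CP(=O)(OCC)OCC
Why: Horner–Wadsworth–Emmons olefination of the dienone methyl ketone, the usual two-carbon extension of β-ionones; the 9E ester should predominate.

Step 23
Reactants: 32 ring B C15 ester
Product: 33 (2E,4E)-5-[(3R,4S)-3,4-bis(tert-butyldimethylsilyloxy)-2,6,6-trimethylcyclohex-1-en-1-yl]-3-methylpenta-2,4-dien-1-ol
Conditions: i-Bu2AlH (2.5 equiv), CH2Cl2, −78 °C; aq. potassium sodium tartrate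
Reagents that add atoms: none
Why: 1,2-Reduction of the conjugated ester by the aluminium hydride, with a neutral work-up because C4–O is now allylic to an electron-rich triene.

Step 24
Reactants: 33 ring B C15 alcohol
Product: 35 [(2E,4E)-5-[(3R,4S)-3,4-bis(tert-butyldimethylsilyloxy)-2,6,6-trimethylcyclohex-1-en-1-yl]-3-methylpenta-2,4-dien-1-yl]triphenylphosphonium bromide, via allylic bromide 34 (not isolated)
Conditions: CBr4 (1.2 equiv), PPh3 (1.25 equiv), CH2Cl2, −30 °C; then PPh3 (1.5 equiv), −30 °C → rt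
Reagents that add atoms: carbon tetrabromide BrC(Br)(Br)Br; triphenylphosphine c1ccc(cc1)P(c1ccccc1)c1ccccc1
Why: Appel bromination and SN2 quaternisation of PPh3 in one flask under acid-free conditions; the labile bromide is trapped as it forms and the phosphonium group then lowers the tendency of C4–O to ionise.

**Assembly**

Step 25
Reactants: 35 ring B C15 phosphonium bromide; 36 (2E,4E,6E)-2,7-dimethylocta-2,4,6-trienedial
Product: 38 (3S,4R)-3,4-bis(tert-butyldimethylsilyloxy)-12'-apo-β-caroten-12'-al, via ylide 37 (not isolated)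
Conditions: 36 (3 equiv), NaOMe (slow addition), CH2Cl2/MeOH, 0 °C → rt; then n-heptane, reflux
Reagents that add atoms: none
Why: Wittig olefination: the semi-stabilised allylic ylide condenses with one formyl group of the dialdehyde used in excess to form C11=C12, and heating isomerises the hindered 11Z part to the all-E apo-aldehyde.

Step 26
Reactants: 18 ring A C15 phosphonium bromide; 38 ring B C25 apo-aldehyde
Product: 40 (3S,4R,3'R,6'R)-3,4,3'-tris(tert-butyldimethylsilyloxy)-β,ε-carotene, via ylide 39 (not isolated)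
Conditions: NaOMe, CH2Cl2/MeOH, 0 °C → rt; then n-heptane, reflux, dark
Reagents that add atoms: none
Why: Wittig olefination forming C11'=C12', followed by thermal Z → E isomerisation; the basic medium leaves the four stereocentres, the ring A alkene position and the silyl ethers alone.

Step 27
Reactants: 40 tris-silyl ether of the target
Product: 41 (3S,4R,3'R,6'R)-β,ε-carotene-3,4,3'-triol (CNP0191612.1)
Conditions: Bu4NF (6 equiv), THF, 0 → 40 °C, dark, Ar; H2O
Reagents that add atoms: none
Why: Fluoride-induced cleavage of the three silyl ethers (Si–F bond formation); non-acidic conditions are chosen because the C4 and C3' allylic C–O bonds of the free polyene ionise in acid.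

**Compound list**

1 | (R)-epichlorohydrin | ClC[C@H]1CO1 | starting material
2 | isopropenylmagnesium bromide | C=C(C)[Mg]Br | starting material
3 | (R)-1-chloro-4-methylpent-4-en-2-ol (not isolated) | ClC[C@H](O)CC(C)=C | intermediate
4 | (R)-2-(2-methylprop-2-en-1-yl)oxirane | C=C(C)C[C@@H]1CO1 | intermediate
5 | lithium acetylide–ethylenediamine complex | [Li+].[C-]#C.NCCN | starting material
6 | (R)-2-methylhept-1-en-6-yn-4-ol | C=C(C)C[C@@H](O)CC#C | intermediate
7 | (R,E)-alkenylalane, dimethylaluminium alkoxide of 1-(dimethylalumanyl)-2,6-dimethylhepta-1,6-dien-4-ol (not isolated) | C=C(C)C[C@@H](O[Al](C)C)C/C(C)=C/[Al](C)C | intermediate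
8 | (1E,4R)-1-iodo-2,6-dimethylhepta-1,6-dien-4-ol | C=C(C)C[C@@H](O)C/C(C)=C/I | intermediate
9 | methyl vinyl ketone (but-3-en-2-one) | C=CC(C)=O | starting material
10 | (3E,5E,8R)-8-hydroxy-6,10-dimethylundeca-3,5,10-trien-2-one | C=C(C)C[C@@H](O)C/C(C)=C/C=C/C(C)=O | intermediate
11 | (3E,5E,8R)-6,10-dimethyl-2-oxoundeca-3,5,10-trien-8-yl acetate | C=C(C)C[C@@H](OC(C)=O)C/C(C)=C/C=C/C(C)=O | intermediate
12 | (3R,6R)-3-acetoxy-α-ionone | CC1=C[C@H](OC(C)=O)CC(C)(C)[C@H]1/C=C/C(C)=O | intermediate
13 | (3R,6R)-3-hydroxy-α-ionone | CC1=C[C@H](O)CC(C)(C)[C@H]1/C=C/C(C)=O | intermediate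
14 | (3R,6R)-3-(tert-butyldimethylsilyloxy)-α-ionone | CC1=C[C@H](O[Si](C)(C)C(C)(C)C)CC(C)(C)[C@H]1/C=C/C(C)=O | intermediate
15 | ethyl (2E,4E)-5-[(1R,4R)-4-(tert-butyldimethylsilyloxy)-2,6,6-trimethylcyclohex-2-en-1-yl]-3-methylpenta-2,4-dienoate | CC1=C[C@H](O[Si](C)(C)C(C)(C)C)CC(C)(C)[C@H]1/C=C/C(C)=C/C(=O)OCC | intermediate
16 | (2E,4E)-5-[(1R,4R)-4-(tert-butyldimethylsilyloxy)-2,6,6-trimethylcyclohex-2-en-1-yl]-3-methylpenta-2,4-dien-1-ol | CC1=C[C@H](O[Si](C)(C)C(C)(C)C)CC(C)(C)[C@H]1/C=C/C(C)=C/CO | intermediate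
17 | ring A C15 allylic bromide (1-bromo analogue of 16, not isolated) | CC1=C[C@H](O[Si](C)(C)C(C)(C)C)CC(C)(C)[C@H]1/C=C/C(C)=C/CBr | intermediate
18 | ring A C15 triphenylphosphonium bromide | CC1=C[C@H](O[Si](C)(C)C(C)(C)C)CC(C)(C)[C@H]1/C=C/C(C)=C/C[P+](c1ccccc1)(c1ccccc1)c1ccccc1.[Br-] | intermediate
19 | (S)-epichlorohydrin | ClC[C@@H]1CO1 | starting material
20 | (S)-1-chloro-4-methylpent-4-en-2-ol (not isolated) | ClC[C@@H](O)CC(C)=C | intermediate
21 | (S)-2-(2-methylprop-2-en-1-yl)oxirane | C=C(C)C[C@H]1CO1 | intermediate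
22 | (S)-2-methylhept-1-en-6-yn-4-ol | C=C(C)C[C@H](O)CC#C | intermediate
23 | (S,E)-alkenylalane, enantiomer of 7 (not isolated) | C=C(C)C[C@H](O[Al](C)C)C/C(C)=C/[Al](C)C | intermediate
24 | (1E,4S)-1-iodo-2,6-dimethylhepta-1,6-dien-4-ol | C=C(C)C[C@H](O)C/C(C)=C/I | intermediate
25 | (3E,5E,8S)-8-hydroxy-6,10-dimethylundeca-3,5,10-trien-2-one | C=C(C)C[C@H](O)C/C(C)=C/C=C/C(C)=O | intermediate
26 | (3E,5E,8S)-6,10-dimethyl-2-oxoundeca-3,5,10-trien-8-yl acetate | C=C(C)C[C@H](OC(C)=O)C/C(C)=C/C=C/C(C)=O | intermediate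
27 | (3S,6S)-3-acetoxy-α-ionone | CC1=C[C@@H](OC(C)=O)CC(C)(C)[C@@H]1/C=C/C(C)=O | intermediate
28 | (3S,6S)-3-hydroxy-α-ionone | CC1=C[C@@H](O)CC(C)(C)[C@@H]1/C=C/C(C)=O | intermediate
29 | (3S,4S,5R,6S)-4,5-epoxy-3-hydroxy-4,5-dihydro-α-ionone | C[C@]12O[C@H]1[C@@H](O)CC(C)(C)[C@@H]2/C=C/C(C)=O | intermediate
30 | (3S,4R)-3,4-dihydroxy-β-ionone (cis-diol) | CC(=O)/C=C/C1=C(C)[C@@H](O)[C@@H](O)CC1(C)C | intermediate
31 | (3S,4R)-3,4-bis(tert-butyldimethylsilyloxy)-β-ionone | CC(=O)/C=C/C1=C(C)[C@@H](O[Si](C)(C)C(C)(C)C)[C@@H](O[Si](C)(C)C(C)(C)C)CC1(C)C | intermediate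
32 | ethyl (2E,4E)-5-[(3R,4S)-3,4-bis(tert-butyldimethylsilyloxy)-2,6,6-trimethylcyclohex-1-en-1-yl]-3-methylpenta-2,4-dienoate | CCOC(=O)/C=C(C)/C=C/C1=C(C)[C@@H](O[Si](C)(C)C(C)(C)C)[C@@H](O[Si](C)(C)C(C)(C)C)CC1(C)C | intermediate
33 | (2E,4E)-5-[(3R,4S)-3,4-bis(tert-butyldimethylsilyloxy)-2,6,6-trimethylcyclohex-1-en-1-yl]-3-methylpenta-2,4-dien-1-ol | OC/C=C(C)/C=C/C1=C(C)[C@@H](O[Si](C)(C)C(C)(C)C)[C@@H](O[Si](C)(C)C(C)(C)C)CC1(C)C | intermediate
34 | ring B C15 allylic bromide (1-bromo analogue of 33, not isolated) | BrC/C=C(C)/C=C/C1=C(C)[C@@H](O[Si](C)(C)C(C)(C)C)[C@@H](O[Si](C)(C)C(C)(C)C)CC1(C)C | intermediate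
35 | ring B C15 triphenylphosphonium bromide | [Br-].c1ccc(cc1)[P+](c1ccccc1)(c1ccccc1)C/C=C(C)/C=C/C1=C(C)[C@@H](O[Si](C)(C)C(C)(C)C)[C@@H](O[Si](C)(C)C(C)(C)C)CC1(C)C | intermediate
36 | (2E,4E,6E)-2,7-dimethylocta-2,4,6-trienedial | O=C/C(C)=C/C=C/C=C(C)/C=O | starting material
37 | ring B C15 phosphorus ylide (not isolated) | c1ccc(cc1)P(c1ccccc1)(c1ccccc1)=C/C=C(C)/C=C/C1=C(C)[C@@H](O[Si](C)(C)C(C)(C)C)[C@@H](O[Si](C)(C)C(C)(C)C)CC1(C)C | intermediate
38 | (3S,4R)-3,4-bis(tert-butyldimethylsilyloxy)-12'-apo-β-caroten-12'-al | O=C/C(C)=C/C=C/C=C(C)/C=C/C=C(C)/C=C/C1=C(C)[C@@H](O[Si](C)(C)C(C)(C)C)[C@@H](O[Si](C)(C)C(C)(C)C)CC1(C)C | intermediate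
39 | ring A C15 phosphorus ylide (not isolated) | CC1=C[C@H](O[Si](C)(C)C(C)(C)C)CC(C)(C)[C@H]1/C=C/C(C)=C/C=P(c1ccccc1)(c1ccccc1)c1ccccc1 | intermediate
40 | (3S,4R,3'R,6'R)-3,4,3'-tris(tert-butyldimethylsilyloxy)-β,ε-carotene | CC1=C[C@H](O[Si](C)(C)C(C)(C)C)CC(C)(C)[C@H]1/C=C/C(C)=C/C=C/C(C)=C/C=C/C=C(C)/C=C/C=C(C)/C=C/C1=C(C)[C@@H](O[Si](C)(C)C(C)(C)C)[C@@H](O[Si](C)(C)C(C)(C)C)CC1(C)C | intermediate
41 | (3S,4R,3'R,6'R)-β,ε-carotene-3,4,3'-triol | CC1=C[C@H](O)CC(C)(C)[C@H]1/C=C/C(C)=C/C=C/C(C)=C/C=C/C=C(C)/C=C/C=C(C)/C=C/C1=C(C)[C@@H](O)[C@@H](O)CC1(C)C | target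

**Step count and risks**

Total: 27 steps. Longest linear sequence: 16 steps (steps 12–27, from 19 to 41). The ring A branch (steps 1–11) joins in step 26.

Steps most likely to fail:

1. Step 6 (the key step; step 17 is the same reaction on the enantiomer and shares the risk).
 - What may go wrong: O-protonation of the dienone slows ring closure, so the C1' cation may lose a proton towards C2' to a prenyl-type allylic acetate that ionises. The cation may also be held by the acetate carbonyl, or the allylic acetate of the product may ionise. Acid-induced E/Z equilibration of C5'=C6' would erode the 3',6'-trans selectivity.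
 - Fallback (ring closure at the enoate stage, enone added afterwards), setting out from iodide 8 and coming back at 13:
   - Methoxycarbonylation of 8 (PdCl2(PPh3)2, CO, MeOH, Et3N) should give methyl (2E,5R)-5-hydroxy-3,7-dimethylocta-2,7-dienoate F1.
   - Acetylation should give methyl (2E,5R)-5-acetoxy-3,7-dimethylocta-2,7-dienoate F2.
   - Acid cyclisation of this geranate-type ester (BF3·OEt2 or 85% H3PO4, the established route from geranic esters to α-cyclogeranates) should give methyl (1R,4R)-4-acetoxy-2,6,6-trimethylcyclohex-2-ene-1-carboxylate F3. The ester carbonyl is far less basic than the dienone and leaves the terminating alkene nucleophilic.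
   - LiAlH4 should give (1R,4R)-4-(hydroxymethyl)-3,5,5-trimethylcyclohex-2-en-1-ol F4.
   - TEMPO/PhI(OAc)2 should oxidise the primary alcohol preferentially to (1R,4R)-4-hydroxy-2,6,6-trimethylcyclohex-2-ene-1-carbaldehyde F5.
   - Wittig reaction with Ph3P=CHC(O)CH3 in toluene should give 13.
   - Run from iodide 24, the same sequence should give the enantiomeric hydroxy ester F6, acetoxy ester F7, cyclised ester F8, diol F9 and hydroxy aldehyde F10, and come back at 28.

2. Step 24.
 - What may go wrong: heterolysis of the allylic C–Br bond of 34 gives a heptatrienyl cation that loses H4 or the C4 silyloxy group (retro-type elimination) before PPh3 captures it.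
 - Fallback (the two coupling partners change roles, so ring B never passes through an allylic halide), setting out from 33 and 18 and coming back at 40:
   - MnO2 oxidation of 33 should give (2E,4E)-5-[(3R,4S)-3,4-bis(tert-butyldimethylsilyloxy)-2,6,6-trimethylcyclohex-1-en-1-yl]-3-methylpenta-2,4-dienal F11.
   - Wittig reaction of 18 with excess 36 (as in step 25) should give (3R,6R)-3-(tert-butyldimethylsilyloxy)-12'-apo-ε-caroten-12'-al F12.
   - NaBH4 should give the corresponding 12'-apo-ε-caroten-12'-ol F13.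
   - Appel bromination should give the allylic bromide F14, and PPh3 in the same flask the C25 triphenylphosphonium bromide F15.
   - Wittig reaction of F15 with F11 (NaOMe, then thermal isomerisation) should form C11=C12 and give 40.

3. Step 27.
 - What may go wrong: slow cleavage of the hindered C4 silyl ether next to the C3 silyl ether, so that long exposure to basic fluoride isomerises or degrades the complete polyene triol.
 - Fallback (the hindered groups are removed before the last C–C bond is made), setting out from 38 and coming back at 41: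
   - Bu4NF buffered with AcOH should convert 38 into (3S,4R)-3,4-dihydroxy-12'-apo-β-caroten-12'-al F16 at the more robust C25 stage.
   - Wittig reaction of F16 with 18 (extra NaOMe; free hydroxyl groups are tolerated) should give (3S,4R,3'R,6'R)-3'-(tert-butyldimethylsilyloxy)-β,ε-carotene-3,4-diol F17.
   - Brief Bu4NF treatment should remove the remaining unhindered ring A silyl ether and give 41.

**Further compounds**

F1 | step 6 | methyl (2E,5R)-5-hydroxy-3,7-dimethylocta-2,7-dienoate | C=C(C)C[C@@H](O)C/C(C)=C/C(=O)OC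
F2 | step 6 | methyl (2E,5R)-5-acetoxy-3,7-dimethylocta-2,7-dienoate | C=C(C)C[C@@H](OC(C)=O)C/C(C)=C/C(=O)OC
F3 | step 6 | methyl (1R,4R)-4-acetoxy-2,6,6-trimethylcyclohex-2-ene-1-carboxylate | CC1=C[C@H](OC(C)=O)CC(C)(C)[C@H]1C(=O)OC
F4 | step 6 | (1R,4R)-4-(hydroxymethyl)-3,5,5-trimethylcyclohex-2-en-1-ol | CC1=C[C@H](O)CC(C)(C)[C@H]1CO
F5 | step 6 | (1R,4R)-4-hydroxy-2,6,6-trimethylcyclohex-2-ene-1-carbaldehyde | CC1=C[C@H](O)CC(C)(C)[C@H]1C=O
F6 | step 17 | methyl (2E,5S)-5-hydroxy-3,7-dimethylocta-2,7-dienoate | C=C(C)C[C@H](O)C/C(C)=C/C(=O)OC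
F7 | step 17 | methyl (2E,5S)-5-acetoxy-3,7-dimethylocta-2,7-dienoate | C=C(C)C[C@H](OC(C)=O)C/C(C)=C/C(=O)OC
F8 | step 17 | methyl (1S,4S)-4-acetoxy-2,6,6-trimethylcyclohex-2-ene-1-carboxylate | CC1=C[C@@H](OC(C)=O)CC(C)(C)[C@@H]1C(=O)OC
F9 | step 17 | (1S,4S)-4-(hydroxymethyl)-3,5,5-trimethylcyclohex-2-en-1-ol | CC1=C[C@@H](O)CC(C)(C)[C@@H]1CO
F10 | step 17 | (1S,4S)-4-hydroxy-2,6,6-trimethylcyclohex-2-ene-1-carbaldehyde | CC1=C[C@@H](O)CC(C)(C)[C@@H]1C=O
F11 | step 24 | (2E,4E)-5-[(3R,4S)-3,4-bis(tert-butyldimethylsilyloxy)-2,6,6-trimethylcyclohex-1-en-1-yl]-3-methylpenta-2,4-dienal | O=C/C=C(C)/C=C/C1=C(C)[C@@H](O[Si](C)(C)C(C)(C)C)[C@@H](O[Si](C)(C)C(C)(C)C)CC1(C)C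
F12 | step 24 | (3R,6R)-3-(tert-butyldimethylsilyloxy)-12'-apo-ε-caroten-12'-al | CC1=C[C@H](O[Si](C)(C)C(C)(C)C)CC(C)(C)[C@H]1/C=C/C(C)=C/C=C/C(C)=C/C=C/C=C(C)/C=O
F13 | step 24 | (3R,6R)-3-(tert-butyldimethylsilyloxy)-12'-apo-ε-caroten-12'-ol | CC1=C[C@H](O[Si](C)(C)C(C)(C)C)CC(C)(C)[C@H]1/C=C/C(C)=C/C=C/C(C)=C/C=C/C=C(C)/CO
F14 | step 24 | ring A C25 allylic bromide (12'-bromo analogue of F13) | CC1=C[C@H](O[Si](C)(C)C(C)(C)C)CC(C)(C)[C@H]1/C=C/C(C)=C/C=C/C(C)=C/C=C/C=C(C)/CBr
F15 | step 24 | ring A C25 triphenylphosphonium bromide | CC1=C[C@H](O[Si](C)(C)C(C)(C)C)CC(C)(C)[C@H]1/C=C/C(C)=C/C=C/C(C)=C/C=C/C=C(C)/C[P+](c1ccccc1)(c1ccccc1)c1ccccc1.[Br-]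
F16 | step 27 | (3S,4R)-3,4-dihydroxy-12'-apo-β-caroten-12'-al | O=C/C(C)=C/C=C/C=C(C)/C=C/C=C(C)/C=C/C1=C(C)[C@@H](O)[C@@H](O)CC1(C)C
F17 | step 27 | (3S,4R,3'R,6'R)-3'-(tert-butyldimethylsilyloxy)-β,ε-carotene-3,4-diol | CC1=C[C@H](O[Si](C)(C)C(C)(C)C)CC(C)(C)[C@H]1/C=C/C(C)=C/C=C/C(C)=C/C=C/C=C(C)/C=C/C=C(C)/C=C/C1=C(C)[C@@H](O)[C@@H](O)CC1(C)C
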